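The runs come from a simulation on assumed constants; scatter was added.

Multiply the target reading by the partner charge to read the high end of the row, and divide it by that charge to read the low end.

in all of them: substrate 0.42 M
- spring: partner 0.45 equiv; reagent 1.3 equiv; run made earlier
- autumn: partner 1.6 equiv; reagent 1.3 equiv; run made earlier
- dusk: partner 5.4 equiv; reagent 1.3 equiv; run made earlier
- Thursday's: partner 0.600 equiv; reagent 1.30 equiv; time 12 h
- Friday's: partner 1.20 equiv; reagent 1.30 equiv; time 12 h
- Tuesday's: partner 2.50 equiv; reagent 1.30 equiv; time 12 h
- Saturday's: partner 5.00 equiv; reagent 1.30 equiv; time 12 h

| run | time / h | target / % |
|---|---|---|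
| spring | 1.00 | 3.6 |
| spring | 3.00 | 15.7 |
| spring | 6.00 | 24.5 |
| spring | 8.00 | 28.5 |
| spring | 12.0 | 26.8 |
| autumn | 1.00 | 6.7 |
| autumn | 2.00 | 16.6 |
| autumn | 3.00 | 22.1 |
| autumn | 6.00 | 30.5 |
| autumn | 12.0 | 35.2 |
| dusk | 1.00 | 6.0 |
| dusk | 2.00 | 10.5 |
| dusk | 3.00 | 11.5 |
| dusk | 6.00 | 14.5 |
| dusk | 12.0 | 13.2 |

(standard deviation of a reading: 1 percentage point)

- steps under discussion: substrate + reagent -> open intermediate; reagent + partner -> second intermediate; open intermediate + second intermediate -> target; substrate + second intermediate -> side product
- "hardly changes" means that all values lie within two and a half points (for a concentration: within two and a half percent of the largest)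

- amount of target at the end, in percent of the substrate charged for Thursday's, Friday's, Tuesday's, Saturday's, in this order
- the shape of the row from first to last (hardly changes / falls, then rises / falls all the way / rises, then falls / rises all the way)

Reagent is claimed by two paths, one at a rate proportional to c(substrate), the other proportional to c(partner). I assume that at a large partner excess c(partner) stays near its charge. Integrating the ratio of the two rates over the run then sends reagent to open intermediate in inverse proportion to that charge, so target times charge should stand still. Dusk gives K = 0.713, the target reading at 12.0 h times the partner charge. On the low side, partner is the limiting reagent by charge in spring, 0.45 equiv against 1.3 equiv of reagent, and the reading 26.8% gives f = 0.596 of target per partner charged. So I have two branches, f times charge rising and K over charge falling, and they cross at 1.09.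

Now turn the question round. The row has four settings, so on my branches it rises all the way once the crossing passes the geometric mean of the last two charges, 3.54, and falls all the way once the crossing drops below the geometric mean of the first two, 0.849. Two readings, each scattered by 1 percentage point, put the crossing a factor 1.29 above the lower limit and 3.23 below the upper one, so the nearer failure is a row that only falls. My branches give 35.7% for Thursday's, 28.5% for Tuesday's and 14.3% for Saturday's. Friday's lies near the crossing, where they overshoot: autumn's product is 0.563, less than K. So I expect a rounded top near autumn's 35.2%.

The forecast gives 31%, 36%, 28% and 15%, hence rises, then falls, holding that “excess partner diverts reagent into second intermediate”. My Thursday's figure stands higher than its first point and also higher than autumn's 35.2%, so my own figures show no rise before the fall, and there I part from the forecast's shape.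

The flasks give 34.3%, 37.8%, 26.1% and 15.3%: rises, then falls.

    substrate + reagent → open intermediate (k = 0.0300 /M/min)
    reagent + partner → second intermediate (k = 0.0430 /M/min)
    open intermediate + second intermediate → target (k = 0.0330 /M/min)
    substrate + second intermediate → side product (k = 0.0230 /M/min)

The product is 0.653 on Tuesday's and 0.765 on Saturday's, on either side of K = 0.713. The row turns at 0.95 equiv, lower than my crossing. Part of Saturday's low target comes from the wearing away of reagent: with reagent held at its charge, that flask gives 50.7% of target instead of 15.3%. That gain of 35 points is 42% of what Saturday's is missing.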